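Ring A is disconnected at C3–C4. Ring B comes intact from (R)-carvone, whose stereocentre becomes C5; an aldol with acrolein builds quaternary C10 and the C1 carbinol, and the oxidised isopropenyl carbon C19 is tied to O–C1 as a δ-lactone (C19–O–C1–C10–C5–C4). Because C19 on quaternary C4 sits across ring A from C1, the lactone silyl ketene acetal is an allyl vinyl ether: its Ireland–Claisen shift makes C3–C4, cuts the temporary O–C1 bond and closes ring A in one operation, relaying chirality from C1 to C4 (C19 axial, cis to C20). The ring B enol triflate is then elaborated to the 8α-ol and the diene side chain.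

Key step: step 6

Remark: labdane numbering is used for every compound (ring A = C1–C5 and C10; ring B = C5–C10; side chain C11–C16; C17 on C8; C18 and C19 on C4; C20 on C10); β is the face of C20.
Remark: centres that are erased later are carried as epimer mixtures (C10 in 4–6, C4 in 5–14).

Step 1
Reactants: 1 (R)-(−)-carvone; 2 iodomethane
Product: 4 6-methylcarvone (both C10 epimers), via lithium dienolate 3 (not isolated)
Conditions: LiN(i-Pr)2 (LDA), THF, −78 °C; then MeI, −78 → 0 °C
Reagents that add atoms: iodomethane, CI
Why: Kinetic deprotonation at the CH2 next to the carbonyl (future C10) and C-methylation of the cross-conjugated dienolate is a standard enolate alkylation; the new centre is not controlled because it is re-enolised in step 3.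

Step 2
Reactants: 4 6-methylcarvone
Product: 6 C19 primary alcohol (hydroxy enone), via catechol boronate 5 (not isolated)
Conditions: catecholborane, RhCl(PPh3)3 (cat.), THF, 0 °C → rt; then NaBO3·4H2O, THF/H2O, rt
Reagents that add atoms: sodium perborate, [Na+].[O-]B1OO1
Why: Rhodium-catalysed hydroboration should be chemoselective for the 1,1-disubstituted terminal alkene over the hindered conjugated ketone and its trisubstituted alkene, placing boron on the terminal carbon (anti-Markovnikov); mild perborate oxidation gives the alcohol, and the new C4 centre is erased in step 6.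

Step 3
Reactants: 6 hydroxy enone; 7 acrolein
Product: 9 aldol diol (10β-methyl, 1R carbinol), via dilithium alkoxide enolate 8 (not isolated)
Conditions: LiN(i-Pr)2 (2.2 equiv), THF, −78 °C; acrolein, −78 °C; AcOH quench at −78 °C
Reagents that add atoms: acrolein, C=CC=O
Why: Aldol addition of the tetrasubstituted lithium enolate: acrolein should add to C10 anti to the C5 side chain (as in alkylations of 6-methylcarvone), and the Zimmerman–Traxler chair with vinyl equatorial places the hydroxyl anti to C5, which is the (1R) carbinol needed.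

Step 4
Reactants: 9 aldol diol
Product: 12 vinyl δ-lactone, via hydroxy aldehyde 10 (not isolated), via lactol 11 (not isolated)
Conditions: TEMPO (cat.), PhI(OAc)2, CH2Cl2, rt
Reagents that add atoms: none
Why: Oxidative lactonisation of a 1,5-diol: the primary alcohol is oxidised selectively to the aldehyde, the C1 hydroxyl closes the six-membered lactol, and this is oxidised to the trans-fused lactone without touching a stereocentre.

Step 5
Reactants: 12 vinyl δ-lactone
Product: 14 enol triflate lactone, via lithium enolate 13 (not isolated)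
Conditions: LiBH(s-Bu)3 (L-Selectride), THF, −78 °C; then N-(5-chloro-2-pyridyl)bis(trifluoromethanesulfonimide) (Comins' reagent), −78 → 0 °C
Reagents that add atoms: Comins' reagent, FC(F)(F)S(=O)(=O)N(c1ccc(Cl)cn1)S(=O)(=O)C(F)(F)F
Why: Conjugate (1,4) hydride reduction of the β-unsubstituted enone gives the C8–C9 enolate regiospecifically and O-triflation traps it as the tetrasubstituted enol triflate; the lactone should be inert to the hindered borohydride at −78 °C.

Step 6
Reactants: 14 enol triflate lactone
Product: 17 ring A acid (4β-CO2H, C1=C2), via silyl ketene acetal 15 (not isolated), via trimethylsilyl ester 16 (not isolated)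
Conditions: LiN(i-Pr)2, Me3SiCl, Et3N, THF, −78 °C → rt; toluene, 110 °C; then 1 M HCl, THF, rt
Reagents that add atoms: none
Why: LDA removes the C4 hydrogen of the lactone and Me3SiCl traps the enolate as cyclic silyl ketene acetal 15, an allyl vinyl ether (C4=C19–O–C1–C2=C3) that on heating undergoes a [3,3] sigmatropic shift forming C3–C4 and breaking O–C1 to give silyl ester 16, hydrolysed to 17. The closest known reaction type is the Ireland–Claisen rearrangement of lactone silyl ketene acetals (vinyl lactone to cycloalkenecarboxylic acid). Ring A (C4–C3–C2–C1–C10–C5) is closed by this concerted pericyclic bond formation through the boat transition state that the six-membered lactone imposes, and the lactone ring is opened in the same event. The one new stereocentre, quaternary C4, is controlled by chirality transfer from C1: the axial 1α-vinyl group can bond only to the α face of C4, which leaves C19 axial on the β face (cis to C20) and the methyl equatorial, and both C4 epimers of 14 converge on the same ketene acetal. The step needs enolisation of the lactone in the presence of the enol triflate, which is secured by internal Me3SiCl trapping at −78 °C and by the lactone α-hydrogen being the only acidic C–H.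

Step 7
Reactants: 17 ring A acid; 18 [2-(1,3-dioxolan-2-yl)ethyl]zinc bromide
Product: 20 diene acid with C11–C13 acetal chain, via bromozinc carboxylate 19 (not isolated)
Conditions: 18 (3 equiv), Pd(dppf)Cl2 (cat.), THF, 60 °C; aqueous NH4Cl/dilute HCl work-up
Reagents that add atoms: [2-(1,3-dioxolan-2-yl)ethyl]zinc bromide, Br[Zn]CCC1OCCO1
Why: Negishi cross-coupling of the enol triflate with a primary alkylzinc installs C11–C13 as a protected aldehyde; cyclohexenyl triflates flanked by a quaternary carbon are competent partners, and the acid is carried as its zinc salt at the cost of one equivalent of reagent.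

Step 8
Reactants: 20 diene acid
Product: 21 Δ8(9) acid (ring A saturated)
Conditions: H2 (1 atm), Pd/C, EtOAc, rt
Reagents that add atoms: none
Why: Catalytic hydrogenation should reduce the cis-disubstituted C1=C2 alkene selectively, the tetrasubstituted C8=C9 alkene being inert under these conditions; no stereocentre is formed.

Step 9
Reactants: 21 Δ8(9) acid
Product: 23 8α,19-diol acetal, via organoborane 22 (not isolated)
Conditions: BH3·THF (excess), THF, 0 °C → rt; then NaOH, H2O2, 0 °C → rt
Reagents that add atoms: hydrogen peroxide, OO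
Why: Borane reduces the carboxylic acid to the C19 alcohol and hydroborates the tetrasubstituted alkene by syn addition from the α face (anti to the axial C20) with boron on the less hindered C8, so oxidation with retention should give the 8α-hydroxyl and the 9α-hydrogen (hydroboration–oxidation).

Step 10
Reactants: 23 8α,19-diol acetal
Product: 24 8,13-lactol
Conditions: pyridinium p-toluenesulfonate (cat.), acetone/H2O, 50 °C
Reagents that add atoms: water, O
Why: Acid-catalysed acetal hydrolysis releases the C13 aldehyde, which the tertiary 8-hydroxyl captures as a six-membered lactol; the mild acid should not dehydrate the tertiary alcohol.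

Step 11
Reactants: 24 8,13-lactol; 25 dimethyl (1-diazo-2-oxopropyl)phosphonate
Product: 28 terminal alkyne diol, via hydroxy aldehyde 26 (not isolated), via diazoalkene 27 (not isolated)
Conditions: K2CO3, MeOH, rt
Reagents that add atoms: dimethyl (1-diazo-2-oxopropyl)phosphonate, COP(=O)(OC)C(=[N+]=[N-])C(C)=O
Why: Seyferth–Gilbert homologation with the Ohira–Bestmann reagent: the lactol reacts through its open aldehyde form and the diazoalkene loses N2 with 1,2-hydrogen shift to give the C13≡C14 alkyne.

Step 12
Reactants: 28 terminal alkyne diol; 29 ethylene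
Product: 30 labda-13(16),14-diene-8α,19-diol
Conditions: ethylene (1 atm), second-generation Grubbs catalyst (cat.), toluene, 80 °C
Reagents that add atoms: ethylene, C=C
Why: Enyne cross-metathesis of a terminal alkyne with ethylene gives the 2-substituted 1,3-butadiene directly (C16 and C15 come from ethylene), and free hydroxyl groups are tolerated.

Step 13
Reactants: 30 labda-13(16),14-diene-8α,19-diol; 31 (E)-4-methoxycinnamic acid
Product: 32 CNP0249194.1 (target)
Conditions: N,N'-dicyclohexylcarbodiimide (DCC), DMAP (cat.), CH2Cl2, 0 °C → rt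
Reagents that add atoms: (E)-4-methoxycinnamic acid, COc1ccc(/C=C/C(=O)O)cc1
Why: Steglich esterification should acylate only the primary C19 hydroxyl, the tertiary 8-hydroxyl being unreactive, and the (E)-alkene of the acid is retained.

Compound list
1 | (R)-(−)-carvone, (5R)-2-methyl-5-(prop-1-en-2-yl)cyclohex-2-en-1-one | O=C1C(C)=CC[C@@H](C(C)=C)C1 | starting material
2 | iodomethane | CI | starting material
3 | kinetic lithium dienolate of 1 (deprotonated at the CH2 next to C=O; not isolated) | [Li]OC1=C[C@H](C(C)=C)CC=C1C | intermediate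
4 | 6-methylcarvone, (5R)-2,6-dimethyl-5-(prop-1-en-2-yl)cyclohex-2-en-1-one (both epimers at the methylated carbon, future C10) | O=C1C(C)=CC[C@@H](C(C)=C)C1C | intermediate
5 | catechol boronate of 4, boron on the terminal carbon (C19) of the former isopropenyl group (not isolated) | O=C1C(C)=CC[C@@H](C(C)CB2Oc3ccccc3O2)C1C | intermediate
6 | (5S)-5-(1-hydroxypropan-2-yl)-2,6-dimethylcyclohex-2-en-1-one (epimers at C4 and C10) | O=C1C(C)=CC[C@@H](C(C)CO)C1C | intermediate
7 | acrolein (prop-2-enal) | C=CC=O | starting material
8 | dilithium salt of 6: C19 alkoxide and C9–C10 enolate (not isolated) | [Li]OCC(C)[C@@H]1CC=C(C)C(O[Li])=C1C | intermediate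
9 | aldol diol, 6-[(1R)-1-hydroxyprop-2-en-1-yl]-5-(1-hydroxypropan-2-yl)-2,6-dimethylcyclohex-2-en-1-one; quaternary methyl (C20) cis to the C5 side chain; C4 epimers | O=C1C(C)=CC[C@@H](C(C)CO)[C@]1(C)[C@H](O)C=C | intermediate
10 | C19 aldehyde of 9 (not isolated) | O=C1C(C)=CC[C@@H](C(C)C=O)[C@]1(C)[C@H](O)C=C | intermediate
11 | lactol from 10: C19(OH)–O–C1 ring (not isolated) | O=C1C(C)=CC[C@H]2C(C)C(O)O[C@H](C=C)[C@]12C | intermediate
12 | vinyl δ-lactone, (1R)-1-ethenyl-4,7,8a-trimethyl-4a,5-dihydro-1H-isochromene-3,8(4H,8aH)-dione; lactone C19(=O)–O–C1 trans-fused to ring B (H5 α, C20 β), 1α-vinyl anti to C20, C9 ketone, C7=C8; C4 epimers | O=C1C(C)=CC[C@H]2C(C)C(=O)O[C@H](C=C)[C@]12C | intermediate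
13 | lithium C8–C9 enolate from 1,4-reduction of 12 (not isolated) | [Li]OC1=C(C)CC[C@H]2C(C)C(=O)O[C@H](C=C)[C@]12C | intermediate
14 | enol triflate lactone: as 12 but C9–OSO2CF3 with C8=C9 and C7 saturated; C4 epimers | FC(F)(F)S(=O)(=O)OC1=C(C)CC[C@H]2C(C)C(=O)O[C@H](C=C)[C@]12C | intermediate
15 | cyclic trimethylsilyl ketene acetal of 14, C4=C19(OSiMe3)–O–C1 (not isolated) | FC(F)(F)S(=O)(=O)OC1=C(C)CC[C@H]2C(C)=C(O[Si](C)(C)C)O[C@H](C=C)[C@]12C | intermediate
16 | trimethylsilyl ester of 17 (not isolated) | FC(F)(F)S(=O)(=O)OC1=C(C)CC[C@H]2[C@@](C)(C(=O)O[Si](C)(C)C)CC=C[C@]12C | intermediate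
17 | 9-(trifluoromethylsulfonyloxy)-11,12,13,14,15,16-hexanorlabda-1,8-dien-19-oic acid; 1,4a,6-trimethyl-5-triflyloxy-1,2,4a,7,8,8a-hexahydronaphthalene-1-carboxylic acid, carboxyl cis to the angular methyl, ring-fusion hydrogen trans to it | FC(F)(F)S(=O)(=O)OC1=C(C)CC[C@H]2[C@@](C)(C(=O)O)CC=C[C@]12C | intermediate
18 | [2-(1,3-dioxolan-2-yl)ethyl]zinc bromide | Br[Zn]CCC1OCCO1 | starting material
19 | bromozinc carboxylate of 17 (not isolated) | FC(F)(F)S(=O)(=O)OC1=C(C)CC[C@H]2[C@@](C)(C(=O)O[Zn]Br)CC=C[C@]12C | intermediate
20 | 13,13-(ethylenedioxy)-14,15,16-trinorlabda-1,8-dien-19-oic acid | O1CCOC1CCC1=C(C)CC[C@H]2[C@@](C)(C(=O)O)CC=C[C@]12C | intermediate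
21 | 13,13-(ethylenedioxy)-14,15,16-trinorlabd-8-en-19-oic acid | O1CCOC1CCC1=C(C)CC[C@H]2[C@@](C)(C(=O)O)CCC[C@]12C | intermediate
22 | organoborane from 21: 8α-boryl and 19-O-boryl, drawn monomeric (not isolated) | O1CCOC1CC[C@@H]1[C@@]2(C)CCC[C@](C)(COB)[C@@H]2CC[C@@]1(C)B | intermediate
23 | 13,13-(ethylenedioxy)-14,15,16-trinorlabdane-8α,19-diol | O1CCOC1CC[C@@H]1[C@@]2(C)CCC[C@](C)(CO)[C@@H]2CC[C@@]1(C)O | intermediate
24 | 8α,13-epoxy-14,15,16-trinorlabdane-13,19-diol (lactol, both anomers) | OC1CC[C@@H]2[C@@]3(C)CCC[C@](C)(CO)[C@@H]3CC[C@@]2(C)O1 | intermediate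
25 | dimethyl (1-diazo-2-oxopropyl)phosphonate (Ohira–Bestmann reagent) | COP(=O)(OC)C(=[N+]=[N-])C(C)=O | starting material
26 | 8α,19-dihydroxy-14,15,16-trinorlabdan-13-al, open form of 24 (not isolated) | O=CCC[C@@H]1[C@@]2(C)CCC[C@](C)(CO)[C@@H]2CC[C@@]1(C)O | intermediate
27 | diazoalkene from 26 (not isolated) | [N-]=[N+]=C=CCC[C@@H]1[C@@]2(C)CCC[C@](C)(CO)[C@@H]2CC[C@@]1(C)O | intermediate
28 | 15,16-dinorlabd-13-yne-8α,19-diol | C#CCC[C@@H]1[C@@]2(C)CCC[C@](C)(CO)[C@@H]2CC[C@@]1(C)O | intermediate
29 | ethylene | C=C | starting material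
30 | labda-13(16),14-diene-8α,19-diol | C=CC(=C)CC[C@@H]1[C@@]2(C)CCC[C@](C)(CO)[C@@H]2CC[C@@]1(C)O | intermediate
31 | (E)-4-methoxycinnamic acid | COc1ccc(/C=C/C(=O)O)cc1 | starting material
32 | 8α-hydroxylabda-13(16),14-dien-19-yl (E)-3-(4-methoxyphenyl)prop-2-enoate, CNP0249194.1 | C=CC(=C)CC[C@@H]1[C@@]2(C)CCC[C@](C)(COC(=O)/C=C/c3ccc(OC)cc3)[C@@H]2CC[C@@]1(C)O | target

Total step count: 13. Longest linear sequence: 13 steps, from (R)-carvone.

Steps most likely to fail

Step 3. What may go wrong: poor facial selectivity at the aldehyde carbon in the aldol, so that much of the material carries the C1 epimer whose vinyl group cannot reach C4 in step 6. The fallback sets out from 6 and returns at 9, and sets C1 by reagent-controlled ketone reduction instead of by the aldol transition state. Silylation of 6 (t-BuMe2SiCl, imidazole) should give silyl ether F1. The same LDA/acrolein aldol should give the carbinols F2 as a C1 mixture that is not separated. Dess–Martin periodinane should oxidise it to vinyl ketone F3. BH3·SMe2 with the (S)-methyl-CBS oxazaborolidine, the quaternary C10 acting as the large group, should reduce the vinyl ketone in preference to the hindered ring enone and give the (1R) carbinol F4. Bu4NF then removes the silyl group and returns diol 9.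

Step 6. What may go wrong: silylation of the lactone enolate on carbon, attack of the amide base on the enol triflate, or decomposition of the silyl ketene acetal before it reaches the boat geometry. The fallback sets out from 14 and returns at 17, and runs the rearrangement on a neutral allyl vinyl ether, with no enolate. i-Bu2AlH at −78 °C should reduce 14 to lactol F5. MsCl/Et3N followed by warming should dehydrate it to dihydropyran F6. Heating in toluene at 180 °C (sealed tube) should effect the aliphatic Claisen rearrangement through the same boat arrangement and give aldehyde F7 with C19 axial. NaClO2/NaH2PO4/2-methyl-2-butene should oxidise it to acid 17.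

Step 9. What may go wrong: slow addition of borane to the tetrasubstituted alkene, followed on warming by migration of boron away from C8, so that regiocontrol is lost. The fallback sets out from 21 and returns at 23, and puts the oxygen on C8 as an epoxide and the hydrogen on C9 as a hydrogen atom. LiAlH4 should reduce 21 to alcohol F8. m-Chloroperbenzoic acid should epoxidise the electron-rich alkene from the α face to give 8α,9α-epoxide F9. Cp2TiCl (trivalent titanium, made from Cp2TiCl2 and Zn) with 1,4-cyclohexadiene should open the epoxide homolytically to the C9 radical, which takes a hydrogen atom on the α face, anti to C20, to give 23.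

Further compounds
F1 | step 3 | tert-butyldimethylsilyl ether of 6 (C19–OSi) | O=C1C(C)=CC[C@@H](C(C)CO[Si](C)(C)C(C)(C)C)C1C
F2 | step 3 | aldol adduct of F1 with acrolein, both C1 epimers | O=C1C(C)=CC[C@@H](C(C)CO[Si](C)(C)C(C)(C)C)[C@]1(C)C(O)C=C
F3 | step 3 | C1 vinyl ketone from F2 | O=C1C(C)=CC[C@@H](C(C)CO[Si](C)(C)C(C)(C)C)[C@]1(C)C(=O)C=C
F4 | step 3 | (1R) carbinol, silyl ether of 9 | O=C1C(C)=CC[C@@H](C(C)CO[Si](C)(C)C(C)(C)C)[C@]1(C)[C@H](O)C=C
F5 | step 6 | lactol from reduction of 14 | FC(F)(F)S(=O)(=O)OC1=C(C)CC[C@H]2C(C)C(O)O[C@H](C=C)[C@]12C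
F6 | step 6 | 1-vinyl dihydropyran (cyclic enol ether C4=C19–O–C1) | FC(F)(F)S(=O)(=O)OC1=C(C)CC[C@H]2C(C)=CO[C@H](C=C)[C@]12C
F7 | step 6 | C19 aldehyde corresponding to 17 | FC(F)(F)S(=O)(=O)OC1=C(C)CC[C@H]2[C@@](C)(C=O)CC=C[C@]12C
F8 | step 9 | 13,13-(ethylenedioxy)-14,15,16-trinorlabd-8-en-19-ol | O1CCOC1CCC1=C(C)CC[C@H]2[C@@](C)(CO)CCC[C@]12C
F9 | step 9 | 8α,9α-epoxide of F8 | C(CC1OCCO1)[C@@]23O[C@]2(C)CC[C@H]2[C@@](C)(CO)CCC[C@]32C
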